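I start from a ratio: the rate at which substrate is lost to a side reaction, divided by the rate at which it forms intermediate A. In that ratio time drops out and [substrate] stays.

| flask | substrate | remark | time |
|---|---|---|---|
| teal | 3 M | run made earlier |  |
| violet | 1.5 M | run made earlier |  |
| amber | 2.2 M | run made earlier |  |
| alpha | 3.0 M | a single well-mixed tank run continuously and read at steady state, 45.0 d in it on average |  |
| delta | 3.0 M | a closed flask charged with all of it at once and left for 15 d | 15 d |
| eta | 3.0 M | one stirred flow tank at steady state, fed with the mixture as stated, mean residence time 15 d |  |
| beta | 3.0 M | a tube with plug flow, the mixed feed as stated, residence time 15 d | 15 d |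

| run | time / d | intermediate A / % | target / % |
|---|---|---|---|
| teal | 4.00 | 63.8 | 0 |
| teal | 8.00 | 56.0 | 2.5 |
| teal | 12.0 | 47.8 | 5.7 |
| teal | 15.0 | 42.1 | 7.8 |
| violet | 1.67 | 68.1 | 0 |
| violet | 4.00 | 72.6 | 0.7 |
| violet | 8.00 | 63.7 | 2.8 |
| violet | 12.0 | 55.3 | 6.3 |
| amber | 1.04 | 55.3 | 0 |
| amber | 2.00 | 67.6 | 0.5 |
| amber | 5.00 | 66.5 | 0.7 |
| amber | 12.0 | 51.1 | 5.4 |

(each reading ± 0.5 percentage points)

- the set-up with the highest amount of intermediate A at the outlet or at the end, in percent of the substrate put in ("none" if the first two lie within 2 percentage points) (alpha / delta / eta / beta / none)
- amount of intermediate A at the outlet or at the end, in percent of the substrate put in, alpha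
- amount of intermediate A at the outlet or at the end, in percent of the substrate put in, delta
- amount of intermediate A at the outlet or at the end, in percent of the substrate put in, eta
- amount of intermediate A at the outlet or at the end, in percent of the substrate put in, beta

- the stated concentrations are those of everything mixed, before any reaction; amounts are the same in each set-up
- the numbers in the tables scatter by 0.5 percentage points (one standard deviation)
- the earlier runs were made in a closed, stirred flask

In the teal flask, intermediate A falls between the first and last readings with a constant of 0.0378 d⁻¹. Put back to zero time, that gives a reading of 74.2% formed at 3 M. The violet flask gives 84.4% at 1.5 M. The yield falls as the charge rises, so I take formation as first order and the loss as second order in substrate. If the share at half the charge stands for the teal run, I get 0.232 L mol⁻¹, the loss ratio per unit of [substrate], a selectivity factor written the other way up.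

Now the ladder, by my own reckoning. Substrate is fastest: the first violet reading gives a formation constant of 1.17 d⁻¹, so its lifetime of 0.853 d is shorter than 15 d. Next comes the decay of intermediate A, with a lifetime of 26.5 d. The closed flask delta and the tube beta repeat the teal charge and time, so I read 42.1% for both. In the tank eta, [substrate] stays near 0.161 M, so the loss ratio is 0.0374. With the decay in the tank, that gives me 58.2%.

The forecast names eta, with 58% there, 36% in alpha, 42.2% in delta and 42.2% in beta. Its ground for eta is that low substrate in a stirred tank favours selectivity, and of delta and beta it says “The flask and the plug-flow tube behave alike”.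

    intermediate B → intermediate C (k = 0.00924 h⁻¹)
    substrate → intermediate A (k = 0.0443 h⁻¹)
    target ⇌ isomer of the product (K = 6.06, k = 0.00512 h⁻¹)
    intermediate C → target (k = 0.00736 h⁻¹)
    intermediate A → intermediate B (k = 0.00157 h⁻¹)
    2 substrate → homo dimer (k = 0.00609 L mol⁻¹ h⁻¹)

The flasks give 57.6% in eta, 42.7% in delta and beta, and 35.8% in alpha. The half-life of substrate by its passing into intermediate A alone, 0.65 d, is shorter than the 18 d of intermediate A by its passing into intermediate B alone, and with the constants above, [substrate] of 0.170 M in eta gives a loss ratio toward homo dimer of 0.0466, against 0.825 at the charge of delta. In alpha, my estimate from the readings, with [substrate] of 0.0558 M, gives a loss ratio of 0.0129 and 35.9% of intermediate A, where the flask gives 35.8%.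

The data are simulated from invented constants; the scatter is artificial.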